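(The readings were computed on assumed constants; the scatter is artificial.)

I decided to follow the grey flask by its rate and one ratio, leaving its concentrations aside.

| setting | grey | amber | flask |
|---|---|---|---|
| substrate | 0.031 M | 0.031 M | 0.031 M |
| partner | 0.50 equiv | 0.50 equiv | 0.500 equiv |
| free catalyst | 2.6 mol% | 2.6 mol% | 2.6 mol% |
| impurity | 0.87 mM | 0.43 mM | 0.87 mM |
| temperature | 25 °C | 10 °C | 25 °C |
| remark | the very flask that is asked about, followed so far | run made earlier |  |
| time |  |  | 8.0 d |

- grey (time / d: product / %): 1.04: 10.1; 3.00: 10.5; 5.00: 11.9; 8.00: 11.0
- amber (time / d: product / %): 4.00: 23.8; 8.00: 38.5; 12.0: 47.7; 15.0: 49.4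

(each reading ± 0.5 percentage points)

- Wednesday's: at 8.0 d add free catalyst, 100% of the amount charged, then wait 2.5 d
- Thursday's: at 8.0 d take out 90% of the product then present, then wait 2.5 d
- Monday's: at 8.0 d add partner, 100% of the amount charged, then wait 2.5 d
- Friday's: change nothing and wait 2.5 d more
- Saturday's: at 8.0 d raise the temperature by 20 K, then wait 2.5 d

1. product, in percent of the substrate first charged, at 8.0 d
2. what to do for the largest gain in product; "none" if nothing gains more than 2 percentage points (Wednesday's / Thursday's / Monday's / Friday's / Saturday's / none)
3. product present, with what was taken out counted in, in percent of the substrate first charged, after Thursday's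
4. product present, with what was taken out counted in, in percent of the substrate first charged, after Saturday's

- what is taken out of product is counted as made
- the earlier runs were read with a standard deviation of 0.5 percentage points
- additions bring no volume worth counting

The cooler amber run averaged 0.0595 d⁻¹ of the substrate charged over its first 4.00 d, and it was still rising at 12.0 d. Grey averaged 0.0971 d⁻¹ up to 1.04 d, but its later readings merely wandered between 10.5% and 11.9%, so its rate had fallen to nothing visible within the scatter.

Amber differed in temperature and in impurity, and grey, the warmer of the two, was the one that stopped, so I took the impurity as the brake. I assumed that it takes free catalyst one for one. The measure is then the poison ratio ρ, impurity charged over free catalyst charged, 1.08 in grey and 0.533 in amber. On that assumption, once impurity and free catalyst have met, the rate carries a factor of one minus ρ, the live share: 46.7% in amber, but nothing in grey, where ρ stands just above one.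

So I held grey at the mean of its readings, 10.9%. In my reckoning for grey, taking out product, adding partner, waiting or heating each multiply a zero rate. In grey, a second charge of free catalyst meets a small excess of impurity, leaving 92.1% of that charge live, twice amber's share. Scaled by this factor, with warmth left out of the reckoning, amber's rate becomes 0.117 d⁻¹, or 29 percentage points over the 2.5 d. I read amber's last reading of 49.4% as the ceiling that 0.500 equiv of partner allows, taking the partner as the limiting reagent.

The forecast gave 10.9%, Wednesday's, 10.9% and 11%, adding: “Partner, removing product, waiting or heating do nothing with dead catalyst”.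

The simulation gives 11.4% now. Wednesday's gains 38 points, while Thursday's leaves 11.4% and Saturday's 11.4%.

    substrate + free catalyst → catalyst intermediate A (k = 180 M⁻¹ h⁻¹, Ea = 69.0 kJ mol⁻¹)
    partner + catalyst intermediate A ⇌ catalyst intermediate B (K = 127 M⁻¹, k = 350 M⁻¹ h⁻¹, Ea = 59.0 kJ mol⁻¹, ΔH = −46.0 kJ mol⁻¹)
    catalyst intermediate B ⇌ by-product + catalyst intermediate C (K = 0.0118 M, k = 5.04 h⁻¹, Ea = 95.0 kJ mol⁻¹, ΔH = −34.0 kJ mol⁻¹)
    catalyst intermediate C → free catalyst + product (k = 5.68 h⁻¹, Ea = 90.0 kJ mol⁻¹)
    free catalyst + impurity → spent catalyst (k = 3890 M⁻¹ h⁻¹, Ea = 36.0 kJ mol⁻¹)
    (constants at 25 °C)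

The loss of free catalyst to impurity is the largest single effect in the grey flask: the same run without that step reaches 50.0% instead of 11.4%. Grey's ρ puts the impurity left over at 7.41% of its charge, and the flask holds 7.4% at 8.00 d. In the neighbour with 10 mol% of free catalyst, ρ is 0.281, which is below one. That neighbour reaches 50.0% product, with 28.1% of its catalyst spent.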